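Its constants were set for the occasion; the run is a simulation.

Target is made by the first step and eaten by the second, so follow what is left of the charge, not what has been made.

    starting material + reagent ⇌ target + by-product (K1 = 8.51, k1 = 0.0269 M⁻¹ s⁻¹)
    reagent + target → over-reaction product (k2 = 0.0657 M⁻¹ s⁻¹)
    reagent ⇌ dormant form (K3 = 0.33, k3 = 0.0756 s⁻¹)

common to all: reagent 0.275 M

|  | starting material | time | remark |
|---|---|---|---|
| summer | 0.25 M (fed, over 0.800 min) | 1.0 min | a stirred flask in which starting material is dosed at a steady rate over 0.800 min without added volume, worked up at 1.0 min |
| winter | 0.25 M |  | one stirred flow tank at steady state, fed with the mixture as stated, mean residence time 1.0 min |
| midnight | 0.25 M | 1.0 min | everything together in a closed stirred flask, run for 1.0 min |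
| noon | 0.25 M | 1.0 min | plug flow through a tube for 1.0 min, no back-mixing |

- the set-up with the highest share of target in all that became target or over-reaction product, at the outlet or at the end ("none" if the first two lie within 2 percentage points) (summer / winter / midnight / noon / none)
- share of target in all that became target or over-reaction product, at the outlet or at the end, summer
- share of target in all that became target or over-reaction product, at the outlet or at the end, winter
- share of target in all that became target or over-reaction product, at the outlet or at the end, midnight
- share of target in all that became target or over-reaction product, at the outlet or at the end, noon

- the stated concentrations are those of everything mixed, before any reaction; amounts are the same in each set-up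
- the feed brings no volume worth counting
- run time (summer): 1.0 min

You asked for a quick number and bet on summer, so test that bet. Let a, p and o be the fractions of the starting-material charge standing as starting material, target and over-reaction product. Drop the return of the first step for now and test that once a is reckoned: its rate goes with target times by-product, and both start from nothing. Both forward steps use the same free reagent, so divide one by the other and reagent cancels. Keep 2.44 as s: the over-reaction constant over the main constant, the selectivity factor.

Midnight and noon: p = (a − a^s)/(s − 1)

Winter: o/p = s(1 − a)/a

Now find a. The half-life of reagent by the third step, 0.15 min, is shorter than the run of 1.0 min, so take free reagent as 75.2% of the pool.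

Decay of a at the full pool: 0.334 min⁻¹, so a = 0.716

Pool averaged over the run: 82.8%, so a = 0.758

Midnight and noon, share of target: 71.6%

Winter, with the pool at its outlet level of 71.8%: 63.1%

Test of the dropped return, midnight at the end of the run, at that pool, with all converted starting material counted as target: return rate over forward rate 1.52%, so leave it out of this short run.

Summer falls outside these rules, so treat it as a rough guess. Give the dose its mean stay of 0.600 min, which gives a = 0.847 and a share of 81.8%. That ranks summer above midnight, with winter lowest.

The forecast gives 78% for summer, 61.5% for winter, and 71.5% for midnight and 71.5% for noon, names summer as best, and holds that “the flow tank is worst because all its reaction happens at outlet target levels”.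

The simulation gives 77.8% for summer, 61.8% for winter, 70.7% for midnight and 70.7% for noon, so summer stands first. At the asked time, the forward rate of over-reaction over that of the main step, s·p/a, reads 0.371 in summer, lower than the 0.571 at midnight. In the neighbouring summer flask with 0.11 M of reagent, it reads 0.165, and the share of target there is 90.3%.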